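The target is disconnected at the bond between the gem-dimethyl carbon (C6 of the ring) and the chain-bearing ring carbon (C1) of its 2,6,6-trimethylcyclohex-1-enyl ring. This ring, with its tetrasubstituted C1=C2 alkene, is the cyclised terminal diprenyl unit of a linear sesterterpenoid. One cation–olefin monocyclisation by an engineered squalene–hopene cyclase therefore closes the carbocycle and fixes the alkene position in a single, final operation. The precursor is the unprotected acyclic diol–butenolide carrying an (E,E)-homofarnesyl chain. It is assembled by an (E)-selective Wittig reaction between a homofarnesyl-substituted stabilised ylide and an (S)-β-silyloxy furyl aldehyde, followed by furan-to-butenolide oxidation.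

Key step: step 11

Remark: the SMILES is read as the (S)-carbinol with CH2OH trans to the carbinol-side CH2 on its alkene; the hemiacetal and bridgehead centres of 14 and 15 form as mixtures and disappear again.

Step 1
Reactants: 1 ethyl 3-(furan-3-yl)-3-oxopropanoate
Product: 2 ethyl (3S)-3-(furan-3-yl)-3-hydroxypropanoate
Conditions: RuCl(p-cymene)[(S,S)-TsDPEN] (cat.), HCO2H/Et3N (5:2), DMF, 40 °C
Reagents that add atoms: none
Why: Noyori asymmetric transfer hydrogenation of an aryl ketone, in which the (S,S)-ligand delivers hydride through the outer-sphere six-membered transition state with the furyl ring held against the η6-arene, which should set the (S)-carbinol while furan and ester stay untouched.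

Step 2
Reactants: 2 ethyl (3S)-3-(furan-3-yl)-3-hydroxypropanoate
Product: 3 ethyl (3S)-3-(furan-3-yl)-3-(triethylsilyloxy)propanoate
Conditions: Et3SiCl, imidazole, CH2Cl2, 0 °C to rt
Reagents that add atoms: chlorotriethylsilane, CC[Si](Cl)(CC)CC
Why: Standard O-silylation of a secondary alcohol, giving an ether that survives hydride and ylide steps yet is cleaved later by dilute acid.

Step 3
Reactants: 3 ethyl (3S)-3-(furan-3-yl)-3-(triethylsilyloxy)propanoate
Product: 4 (3S)-3-(furan-3-yl)-3-(triethylsilyloxy)propanal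
Conditions: iBu2AlH (1.1 equiv), CH2Cl2, −78 °C
Reagents that add atoms: none
Why: Partial ester reduction, in which the tetrahedral aluminium hemiacetal is stable at −78 °C and releases the aldehyde only on work-up; the stereocentre is β to the carbonyl and cannot epimerise.

Step 4
Reactants: 5 (2E,6E)-farnesyl bromide
Product: 7 (3E,7E)-homofarnesol, via homofarnesyl(isopropoxy)dimethylsilane 6 (not isolated)
Conditions: ClCH2SiMe2(OiPr), Mg, THF; then 5, Li2CuCl4 (cat.), THF, −20 to 0 °C; then KF, KHCO3, 30% H2O2, THF/MeOH, rt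
Reagents that add atoms: [(isopropoxydimethylsilyl)methyl]magnesium chloride, CC(C)O[Si](C)(C)C[Mg]Cl; hydrogen peroxide, OO
Why: Copper-catalysed SN2 Grignard coupling at the primary allylic carbon (the fully substituted γ-carbon is blocked, so the alkene geometry is kept), followed by Tamao–Fleming oxidation of the C–Si bond, gives a one-carbon hydroxymethyl homologation.

Step 5
Reactants: 7 (3E,7E)-homofarnesol
Product: 8 (3E,7E)-homofarnesyl iodide
Conditions: I2, PPh3, imidazole, CH2Cl2, 0 °C
Reagents that add atoms: iodine, II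
Why: Appel-type iodination through SN2 displacement of the alkoxyphosphonium ion, under conditions routinely tolerated by trisubstituted alkenes.

Step 6
Reactants: 8 (3E,7E)-homofarnesyl iodide; 9 ethyl (triphenyl-λ5-phosphanylidene)acetate
Product: 11 ethyl (5E,9E)-6,10,14-trimethyl-2-(triphenyl-λ5-phosphanylidene)pentadeca-5,9,13-trienoate, via alkylated phosphonium iodide 10 (not isolated)
Conditions: 8 (1.1 equiv), MeCN, 80 °C; then 2 M NaOH, CH2Cl2, rt
Reagents that add atoms: none
Why: SN2 C-alkylation of the stabilised ylide by the primary iodide gives the α-alkyl phosphonium salt, which aqueous base deprotonates to the α-substituted stabilised ylide; the ylide is too weakly basic to favour E2 elimination.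

Step 7
Reactants: 4 (3S)-3-(furan-3-yl)-3-(triethylsilyloxy)propanal; 11 ethyl (5E,9E)-6,10,14-trimethyl-2-(triphenyl-λ5-phosphanylidene)pentadeca-5,9,13-trienoate
Product: 12 ethyl (2E,5S)-5-(furan-3-yl)-5-(triethylsilyloxy)-2-[(3E,7E)-4,8,12-trimethyltrideca-3,7,11-trien-1-yl]pent-2-enoate
Conditions: toluene, 90 °C
Reagents that add atoms: none
Why: Wittig olefination with an α-alkyl stabilised ylide, which should place the ester trans to the aldehyde-derived CH2 (the required E geometry, where phosphonate variants tend to leak to Z) and, being base-free, should not eliminate the β-silyloxy group.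

Step 8
Reactants: 12 ethyl (2E,5S)-5-(furan-3-yl)-5-(triethylsilyloxy)-2-[(3E,7E)-4,8,12-trimethyltrideca-3,7,11-trien-1-yl]pent-2-enoate
Product: 13 (2E,5S)-5-(furan-3-yl)-5-(triethylsilyloxy)-2-[(3E,7E)-4,8,12-trimethyltrideca-3,7,11-trien-1-yl]pent-2-en-1-ol
Conditions: iBu2AlH (2.5 equiv), CH2Cl2, −78 to 0 °C
Reagents that add atoms: none
Why: 1,2-Reduction of the enoate to the allylic alcohol by the electrophilic aluminium hydride, which leaves furan, silyl ether and isolated alkenes alone.

Step 9
Reactants: 13 (2E,5S)-5-(furan-3-yl)-5-(triethylsilyloxy)-2-[(3E,7E)-4,8,12-trimethyltrideca-3,7,11-trien-1-yl]pent-2-en-1-ol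
Product: 15 5-hydroxy-4-[(1S,3E,7E,11E)-4-(hydroxymethyl)-8,12,16-trimethyl-1-(triethylsilyloxy)heptadeca-3,7,11,15-tetraen-1-yl]furan-2(5H)-one (hemiacetal epimers), via furan endoperoxide 14 (not isolated)
Conditions: O2, hν (visible), tetraphenylporphyrin (cat.), iPr2NEt, CH2Cl2, −78 °C
Reagents that add atoms: dioxygen, O=O
Why: [4+2] cycloaddition of singlet oxygen to the furan (faster than the ene reaction of trisubstituted alkenes at −78 °C), then Kornblum–DeLaMare fragmentation in which the hindered amine removes the bridgehead proton remote from the side chain, so the lactone carbonyl forms at the distal α-carbon.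

Step 10
Reactants: 15 5-hydroxy-4-[(1S,3E,7E,11E)-4-(hydroxymethyl)-8,12,16-trimethyl-1-(triethylsilyloxy)heptadeca-3,7,11,15-tetraen-1-yl]furan-2(5H)-one
Product: 18 4-[(1S,3E,7E,11E)-1-hydroxy-4-(hydroxymethyl)-8,12,16-trimethylheptadeca-3,7,11,15-tetraen-1-yl]furan-2(5H)-one (acyclic precursor), via sodium hydroxy-enoate 16 (not isolated), via silyl-protected butenolide 17 (not isolated)
Conditions: NaBH4, EtOH, 0 °C; then 1 M HCl, THF, rt
Reagents that add atoms: none
Why: Borohydride reduces the aldehyde of the ring-opened formyl-carboxylate form of the hydroxybutenolide, and acidification then lactonises the cis-γ-hydroxy acid to the butenolide and cleaves the triethylsilyl ether in the same operation.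

Step 11
Reactants: 18 4-[(1S,3E,7E,11E)-1-hydroxy-4-(hydroxymethyl)-8,12,16-trimethylheptadeca-3,7,11,15-tetraen-1-yl]furan-2(5H)-one
Product: 19 4-[(1S,3E,7E)-1-hydroxy-4-(hydroxymethyl)-8-methyl-10-(2,6,6-trimethylcyclohex-1-en-1-yl)deca-3,7-dien-1-yl]furan-2(5H)-one (CNP0151336.1)
Conditions: engineered squalene–hopene cyclase (Alicyclobacillus acidocaldarius enzyme, active-site variant to be selected from a focused library), E. coli whole cells, citrate buffer pH 6.0, Triton X-100 (0.2%), 30 °C; extraction, chromatography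
Reagents that add atoms: none
Why: Proposed new method: the catalytic aspartic acid of the class 2 cyclase protonates the terminal isopropylidene alkene at its CH carbon, the tertiary cation is captured by the CH carbon of the neighbouring trisubstituted alkene, and the new tertiary cation at the methyl-bearing carbon is quenched by loss of the proton on the chain-bearing carbon, giving the tetrasubstituted ring alkene. The closest known reaction type is the truncated cation–olefin cyclisation by which squalene–hopene cyclase variants monocyclise geranylacetone-type substrates and squalene. The six-membered ring closes in a 6-endo-trig mode from a chair-folded terminus. No stereocentre is created, because the two carbons joined end as a gem-dimethyl carbon and an alkene carbon, and the remote (S)-carbinol is not involved. The step needs protonation only at the terminal alkene, termination after one ring, and deprotonation at the chain-bearing carbon instead of at the methyl group or the ring CH2. The substrate contributes the native isoprenoid terminus, an inductively deactivated hydroxymethyl-substituted alkene far from the first-ring cation, and a polar diol–butenolide head that should stay at the channel entrance; the rest must come from an active site reshaped so that the third isoprene unit cannot prefold and a base sits beside the chain-bearing carbon.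

Compound list
1 | ethyl 3-(furan-3-yl)-3-oxopropanoate | CCOC(=O)CC(=O)c1ccoc1 | starting material
2 | ethyl (3S)-3-(furan-3-yl)-3-hydroxypropanoate | CCOC(=O)C[C@H](O)c1ccoc1 | intermediate
3 | ethyl (3S)-3-(furan-3-yl)-3-(triethylsilyloxy)propanoate | CCOC(=O)C[C@H](O[Si](CC)(CC)CC)c1ccoc1 | intermediate
4 | (3S)-3-(furan-3-yl)-3-(triethylsilyloxy)propanal | O=CC[C@H](O[Si](CC)(CC)CC)c1ccoc1 | intermediate
5 | (2E,6E)-farnesyl bromide | CC(C)=CCC/C(C)=C/CC/C(C)=C/CBr | starting material
6 | isopropoxydimethyl[(3E,7E)-4,8,12-trimethyltrideca-3,7,11-trien-1-yl]silane | CC(C)=CCC/C(C)=C/CC/C(C)=C/CC[Si](C)(C)OC(C)C | intermediate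
7 | (3E,7E)-homofarnesol, (3E,7E)-4,8,12-trimethyltrideca-3,7,11-trien-1-ol | CC(C)=CCC/C(C)=C/CC/C(C)=C/CCO | intermediate
8 | (3E,7E)-homofarnesyl iodide, (3E,7E)-1-iodo-4,8,12-trimethyltrideca-3,7,11-triene | CC(C)=CCC/C(C)=C/CC/C(C)=C/CCI | intermediate
9 | ethyl (triphenyl-λ5-phosphanylidene)acetate | CCOC(=O)C=P(c1ccccc1)(c1ccccc1)c1ccccc1 | starting material
10 | [(5E,9E)-1-ethoxy-6,10,14-trimethyl-1-oxopentadeca-5,9,13-trien-2-yl]triphenylphosphonium iodide | CC(C)=CCC/C(C)=C/CC/C(C)=C/CCC(C(=O)OCC)[P+](c1ccccc1)(c1ccccc1)c1ccccc1.[I-] | intermediate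
11 | ethyl (5E,9E)-6,10,14-trimethyl-2-(triphenyl-λ5-phosphanylidene)pentadeca-5,9,13-trienoate | CC(C)=CCC/C(C)=C/CC/C(C)=C/CCC(C(=O)OCC)=P(c1ccccc1)(c1ccccc1)c1ccccc1 | intermediate
12 | ethyl (2E,5S)-5-(furan-3-yl)-5-(triethylsilyloxy)-2-[(3E,7E)-4,8,12-trimethyltrideca-3,7,11-trien-1-yl]pent-2-enoate | CC(C)=CCC/C(C)=C/CC/C(C)=C/CC/C(=C\C[C@H](O[Si](CC)(CC)CC)c1ccoc1)C(=O)OCC | intermediate
13 | (2E,5S)-5-(furan-3-yl)-5-(triethylsilyloxy)-2-[(3E,7E)-4,8,12-trimethyltrideca-3,7,11-trien-1-yl]pent-2-en-1-ol | CC(C)=CCC/C(C)=C/CC/C(C)=C/CC/C(=C\C[C@H](O[Si](CC)(CC)CC)c1ccoc1)CO | intermediate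
14 | 2,3,7-trioxabicyclo[2.2.1]hept-5-ene formed across the two α-carbons of the furan of 13 (side chain on C5 of the bicycle) | CC(C)=CCC/C(C)=C/CC/C(C)=C/CC/C(=C\C[C@H](O[Si](CC)(CC)CC)C1=CC2OOC1O2)CO | intermediate
15 | 5-hydroxy-4-[(1S,3E,7E,11E)-4-(hydroxymethyl)-8,12,16-trimethyl-1-(triethylsilyloxy)heptadeca-3,7,11,15-tetraen-1-yl]furan-2(5H)-one | CC(C)=CCC/C(C)=C/CC/C(C)=C/CC/C(=C\C[C@H](O[Si](CC)(CC)CC)C1=CC(=O)OC1O)CO | intermediate
16 | sodium 4-hydroxy-3-[(1S,3E,7E,11E)-4-(hydroxymethyl)-8,12,16-trimethyl-1-(triethylsilyloxy)heptadeca-3,7,11,15-tetraen-1-yl]but-2-enoate (CH2OH and carboxylate cis) | CC(C)=CCC/C(C)=C/CC/C(C)=C/CC/C(=C\C[C@H](O[Si](CC)(CC)CC)/C(CO)=C/C(=O)[O-])CO.[Na+] | intermediate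
17 | 4-[(1S,3E,7E,11E)-4-(hydroxymethyl)-8,12,16-trimethyl-1-(triethylsilyloxy)heptadeca-3,7,11,15-tetraen-1-yl]furan-2(5H)-one | CC(C)=CCC/C(C)=C/CC/C(C)=C/CC/C(=C\C[C@H](O[Si](CC)(CC)CC)C1=CC(=O)OC1)CO | intermediate
18 | 4-[(1S,3E,7E,11E)-1-hydroxy-4-(hydroxymethyl)-8,12,16-trimethylheptadeca-3,7,11,15-tetraen-1-yl]furan-2(5H)-one | CC(C)=CCC/C(C)=C/CC/C(C)=C/CC/C(=C\C[C@H](O)C1=CC(=O)OC1)CO | intermediate
19 | 4-[(1S,3E,7E)-1-hydroxy-4-(hydroxymethyl)-8-methyl-10-(2,6,6-trimethylcyclohex-1-en-1-yl)deca-3,7-dien-1-yl]furan-2(5H)-one (CNP0151336.1) | CC1=C(CC/C(C)=C/CC/C(=C\C[C@H](O)C2=CC(=O)OC2)CO)C(C)(C)CCC1 | target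

Total step count: 11. Longest linear sequence: 8 steps (steps 1–3 then 7–11, or steps 4–6 then 7–11).

Steps most likely to fail

Step 11. The cyclase may not bind or turn over a substrate with a polar head, may carry the cascade on to a second ring, or may deprotonate towards the exocyclic or trisubstituted ring alkene. The fallback uses known chemistry, sets out from aldehyde 4 and ylide 9, and comes back at target 19; the ring is bought instead of made.
- Dihydro-β-ionone F1 would be converted through its kinetic enol phosphate, diethyl 4-(2,6,6-trimethylcyclohex-1-en-1-yl)but-1-en-2-yl phosphate F2 (LiN(iPr)2, then ClP(O)(OEt)2), and elimination with more LiN(iPr)2 into the terminal alkyne 2-(but-3-yn-1-yl)-1,3,3-trimethylcyclohex-1-ene F3.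
- Negishi syn-methylalumination (Me3Al, Cp2ZrCl2 cat.) would give the (E)-alkenylalane F4, whose ate complex (nBuLi) opens oxirane to the (E)-homoallylic alcohol F5.
- Iodination as in step 5 would give the iodide F6, alkylation of 9 as in step 6 the phosphonium iodide F7 and then the ylide F8, Wittig reaction with 4 the enoate F9, and iBu2AlH the allylic alcohol F10.
- Because singlet oxygen could attack the tetrasubstituted ring alkene, the furan would be oxidised by iridium-catalysed C–H borylation at its free, unhindered α-position ([Ir(OMe)(cod)]2, 4,4′-di-tert-butyl-2,2′-bipyridine, B2pin2) to the furyl boronate F11 and NaBO3·4H2O oxidation to the silyl-protected butenolide F12. 1 M HCl in THF would then give 19.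

Step 9. Singlet oxygen may also attack the four trisubstituted chain alkenes in ene reactions, or the endoperoxide may collapse with the wrong regiochemistry. The fallback sets out from 13 and comes back at 17. Iridium-catalysed C–H borylation of the furan at the α-carbon remote from the side chain (same catalyst system as above) would give the furyl boronate F13. NaBO3·4H2O oxidation would give the 2-hydroxyfuran, which tautomerises (Et3N if needed) to butenolide 17, isolated in this variant. The acid treatment of step 10 would then deliver 18, so neither singlet oxygen nor borohydride is needed.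

Step 6. SN2 attack of the weakly nucleophilic stabilised ylide on an unactivated iodide may be slow, and E2 elimination at the allylic β-hydrogens may compete. The fallback sets out from 8 and comes back at 11. Methylenetriphenylphosphorane F14 (from [Ph3PCH3]Br and nBuLi, THF) would be alkylated by 8 to the phosphonium iodide F15. NaN(SiMe3)2 would give the non-stabilised ylide F16, which ClCO2Et C-acylates at −78 °C to the acylphosphonium chloride F17. A second equivalent of NaN(SiMe3)2 would give 11.

Further compounds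
F1 | step 11 | dihydro-β-ionone, 4-(2,6,6-trimethylcyclohex-1-en-1-yl)butan-2-one | CC(=O)CCC1=C(C)CCCC1(C)C
F2 | step 11 | diethyl 4-(2,6,6-trimethylcyclohex-1-en-1-yl)but-1-en-2-yl phosphate | C=C(CCC1=C(C)CCCC1(C)C)OP(=O)(OCC)OCC
F3 | step 11 | 2-(but-3-yn-1-yl)-1,3,3-trimethylcyclohex-1-ene | C#CCCC1=C(C)CCCC1(C)C
F4 | step 11 | dimethyl[(1E)-2-methyl-4-(2,6,6-trimethylcyclohex-1-en-1-yl)but-1-en-1-yl]alumane | CC1=C(CC/C(C)=C/[Al](C)C)C(C)(C)CCC1
F5 | step 11 | (3E)-4-methyl-6-(2,6,6-trimethylcyclohex-1-en-1-yl)hex-3-en-1-ol | CC1=C(CC/C(C)=C/CCO)C(C)(C)CCC1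
F6 | step 11 | 2-[(3E)-6-iodo-3-methylhex-3-en-1-yl]-1,3,3-trimethylcyclohex-1-ene | CC1=C(CC/C(C)=C/CCI)C(C)(C)CCC1
F7 | step 11 | [(5E)-1-ethoxy-6-methyl-1-oxo-8-(2,6,6-trimethylcyclohex-1-en-1-yl)oct-5-en-2-yl]triphenylphosphonium iodide | CC1=C(CC/C(C)=C/CCC(C(=O)OCC)[P+](c2ccccc2)(c2ccccc2)c2ccccc2)C(C)(C)CCC1.[I-]
F8 | step 11 | ethyl (5E)-6-methyl-8-(2,6,6-trimethylcyclohex-1-en-1-yl)-2-(triphenyl-λ5-phosphanylidene)oct-5-enoate | CC1=C(CC/C(C)=C/CCC(C(=O)OCC)=P(c2ccccc2)(c2ccccc2)c2ccccc2)C(C)(C)CCC1
F9 | step 11 | ethyl (2E,5S)-5-(furan-3-yl)-2-[(3E)-4-methyl-6-(2,6,6-trimethylcyclohex-1-en-1-yl)hex-3-en-1-yl]-5-(triethylsilyloxy)pent-2-enoate | CC1=C(CC/C(C)=C/CC/C(=C\C[C@H](O[Si](CC)(CC)CC)c2ccoc2)C(=O)OCC)C(C)(C)CCC1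
F10 | step 11 | (2E,5S)-5-(furan-3-yl)-2-[(3E)-4-methyl-6-(2,6,6-trimethylcyclohex-1-en-1-yl)hex-3-en-1-yl]-5-(triethylsilyloxy)pent-2-en-1-ol | CC1=C(CC/C(C)=C/CC/C(=C\C[C@H](O[Si](CC)(CC)CC)c2ccoc2)CO)C(C)(C)CCC1
F11 | step 11 | pinacol boronate of F10 at the furan α-carbon remote from the side chain | CC1=C(CC/C(C)=C/CC/C(=C\C[C@H](O[Si](CC)(CC)CC)c2coc(B3OC(C)(C)C(C)(C)O3)c2)CO)C(C)(C)CCC1
F12 | step 11 | triethylsilyl ether of 19 at the secondary carbinol | CC1=C(CC/C(C)=C/CC/C(=C\C[C@H](O[Si](CC)(CC)CC)C2=CC(=O)OC2)CO)C(C)(C)CCC1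
F13 | step 9 | pinacol boronate of 13 at the furan α-carbon remote from the side chain | CC(C)=CCC/C(C)=C/CC/C(C)=C/CC/C(=C\C[C@H](O[Si](CC)(CC)CC)c1coc(B2OC(C)(C)C(C)(C)O2)c1)CO
F14 | step 6 | methylenetriphenylphosphorane | C=P(c1ccccc1)(c1ccccc1)c1ccccc1
F15 | step 6 | [(4E,8E)-5,9,13-trimethyltetradeca-4,8,12-trien-1-yl]triphenylphosphonium iodide | CC(C)=CCC/C(C)=C/CC/C(C)=C/CCC[P+](c1ccccc1)(c1ccccc1)c1ccccc1.[I-]
F16 | step 6 | triphenyl[(4E,8E)-5,9,13-trimethyltetradeca-4,8,12-trien-1-ylidene]-λ5-phosphane | CC(C)=CCC/C(C)=C/CC/C(C)=C/CCC=P(c1ccccc1)(c1ccccc1)c1ccccc1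
F17 | step 6 | [(5E,9E)-1-ethoxy-6,10,14-trimethyl-1-oxopentadeca-5,9,13-trien-2-yl]triphenylphosphonium chloride | CC(C)=CCC/C(C)=C/CC/C(C)=C/CCC(C(=O)OCC)[P+](c1ccccc1)(c1ccccc1)c1ccccc1.[Cl-]
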